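**Plan**
- The last-stage cut is the central Cα–Cβ bond of the CH2CH2 bridge between C2 of the 4-pyranone (ring B) and the guaiacyl ring (ring C).
- Enabling feature: Cβ is the benzylic carbon para to the free OH of the 4-hydroxy-3-methoxyphenyl ring, so it is the exocyclic terminus of a para-quinone methide. Cα is the C2 methyl carbon of a 2-methylchromone, acidified through C2=C3–C4=O.
- Earlier cuts: O1–C2 and the C3–C2 bond of ring B lead back to 2-hydroxy-4,5-dimethoxyacetophenone and ethyl acetate. The benzylic C–S bond of the quinone methide precursor leads back to vanillyl alcohol and PhSO2Na.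
- Forward: Claisen acylation, then acid closure of ring B onto the preformed ring A. In parallel, the sulfone is made in one step, and the two halves are joined last, without protecting groups.
- The target is achiral and has no stereogenic alkene, so no stereochemistry has to be set.

Key step: step 4

Assumption: diketone 2 is drawn in its open diketo form. It should exist together with its enol and cyclic hemiketal tautomers, all of which converge on 3 in step 2.

**Step 1**
Reactants: 1 1-(2-hydroxy-4,5-dimethoxyphenyl)ethanone
Product: 2 1-(2-hydroxy-4,5-dimethoxyphenyl)butane-1,3-dione
Conditions: NaH (4 equiv), EtOAc (excess), THF, 0 °C → reflux; 1 M HCl quench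
Reagents that add atoms: ethyl acetate, CCOC(C)=O
Why: Crossed Claisen condensation: NaH turns 1 into its phenoxide–enolate dianion, the enolate carbon is acylated by ethyl acetate, and the final irreversible deprotonation of the 1,3-diketone pulls the equilibrium over, as is routine for 2-hydroxyacetophenones on the way to 2-methylchromones.

**Step 2**
Reactants: 2 1-(2-hydroxy-4,5-dimethoxyphenyl)butane-1,3-dione
Product: 3 6,7-dimethoxy-2-methyl-4H-chromen-4-one
Conditions: conc. H2SO4 (cat.), AcOH, 90 °C
Reagents that add atoms: none
Why: Acid-catalysed cyclodehydration (the closing half of the classical Claisen route to chromones): the phenolic OH adds to the protonated terminal ketone to give the six-membered hemiketal and loss of water installs C2=C3, while the aryl methyl ethers are inert to catalytic acid at this temperature.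

**Step 3**
Reactants: 4 vanillyl alcohol (4-(hydroxymethyl)-2-methoxyphenol); 5 sodium benzenesulfinate
Product: 6 2-methoxy-4-[(phenylsulfonyl)methyl]phenol
Conditions: aq. HCO2H, rt → 40 °C, product collected by filtration
Reagents that add atoms: none
Why: Dehydrative sulfonylation of an electron-rich benzylic alcohol (SN1-type S-alkylation of a sulfinate): formic acid ionises the para-hydroxybenzylic C–O bond and the soft sulfur of benzenesulfinate captures the stabilised cation, any kinetically formed sulfinate or formate ester re-ionising under the same conditions until the stable sulfone crystallises.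

**Step 4**
Reactants: 3 6,7-dimethoxy-2-methyl-4H-chromen-4-one; 6 2-methoxy-4-[(phenylsulfonyl)methyl]phenol
Product: 11 2-[2-(4-hydroxy-3-methoxyphenyl)ethyl]-6,7-dimethoxy-4H-chromen-4-one, via lithium dienolate 7 (not isolated), via lithium phenoxide of the sulfone 8 (not isolated), via para-quinone methide 9 (not isolated), via lithium phenoxide of the target 10 (not isolated)
Conditions: flask A: 3 (1.5 equiv), LiN(SiMe3)2 (1.5 equiv), THF, −78 °C; flask B: 6 (1.0 equiv), LiN(SiMe3)2 (1.0 equiv), THF, −78 °C; B cannulated into A, DMPU, −78 → 0 °C; 1 M HCl quench
Reagents that add atoms: none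
Why: Proposed new method: LiN(SiMe3)2 removes a proton from the C2 methyl group of 3, a vinylogous methyl ketone through C2=C3–C4=O, to give the cross-conjugated dienolate 7, while the separately formed phenoxide 8 pushes out benzenesulfinate on warming (1,6-elimination) and releases the quinone methide 9. The exocyclic CH2 terminus of 7 then adds to the exocyclic methylene of 9, the gain of aromaticity in ring C makes the C–C bond formation irreversible, and the acidic quench of phenoxide 10 hands over the free phenol 11. The closest known reaction types are the 1,6-conjugate addition of stabilised carbanions to para-quinone methides set free by base from 4-hydroxybenzyl sulfones and the lateral alkylation of lithiated 2-methylchromones and 2-methyl-4-pyranones; only their union is new. No ring is closed and no stereocentre is created. The step needs site selectivity for the exocyclic carbon of 7 over C3 and over the C4 oxygen, which the substrate secures because only attack through the terminal carbon restores the conjugated 4-pyranone and because the soft, unhindered methylene of 9 favours carbon over oxygen. Oligomerisation of 9 and a second benzylation are held back by the excess of 7, by the absence of free amide base and by the reversible re-addition of sulfinate, which keeps the standing concentration of 9 low.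

**Compound list**
1 | 1-(2-hydroxy-4,5-dimethoxyphenyl)ethanone | CC(=O)c1cc(OC)c(OC)cc1O | starting material
2 | 1-(2-hydroxy-4,5-dimethoxyphenyl)butane-1,3-dione | CC(=O)CC(=O)c1cc(OC)c(OC)cc1O | intermediate
3 | 6,7-dimethoxy-2-methyl-4H-chromen-4-one | Cc1cc(=O)c2cc(OC)c(OC)cc2o1 | intermediate
4 | vanillyl alcohol (4-(hydroxymethyl)-2-methoxyphenol) | COc1cc(CO)ccc1O | starting material
5 | sodium benzenesulfinate | [Na+].[O-]S(=O)c1ccccc1 | starting material
6 | 2-methoxy-4-[(phenylsulfonyl)methyl]phenol | COc1cc(CS(=O)(=O)c2ccccc2)ccc1O | intermediate
7 | lithium 6,7-dimethoxy-2-methylidene-2H-chromen-4-olate | [Li+].C=C1C=C([O-])c2cc(OC)c(OC)cc2O1 | intermediate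
8 | lithium 2-methoxy-4-[(phenylsulfonyl)methyl]phenolate | [Li+].COc1cc(CS(=O)(=O)c2ccccc2)ccc1[O-] | intermediate
9 | 2-methoxy-4-methylidenecyclohexa-2,5-dien-1-one | COC1=CC(=C)C=CC1=O | intermediate
10 | lithium 4-[2-(6,7-dimethoxy-4-oxo-4H-chromen-2-yl)ethyl]-2-methoxyphenolate | [Li+].COc1cc(CCc2cc(=O)c3cc(OC)c(OC)cc3o2)ccc1[O-] | intermediate
11 | 2-[2-(4-hydroxy-3-methoxyphenyl)ethyl]-6,7-dimethoxy-4H-chromen-4-one | COc1cc(CCc2cc(=O)c3cc(OC)c(OC)cc3o2)ccc1O | target

Total step count: 4
Longest linear sequence: 3 steps (1 → 2 → 3 → 11). The sulfone branch (4 + 5 → 6) adds one step in parallel.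

**Steps most likely to fail**

1. Step 4.
   - What may go wrong:
     - The lithium phenoxide may expel sulfinate too slowly at temperatures the dienolate tolerates.
     - The unsubstituted quinone methide may oligomerise faster than it is intercepted.
     - Proton exchange between dienolate and product may lead to a second benzylation at Cα.
     - The dienolate may add in Michael fashion to C2 of neutral chromone.
   - Fallback (known chemistry): setting out from 3, a base-mediated vinylogous aldol condensation with commercial 4-(benzyloxy)-3-methoxybenzaldehyde (COc1cc(C=O)ccc1OCc1ccccc1; NaOEt, EtOH, rt → reflux) should give (E)-2-[2-(4-benzyloxy-3-methoxyphenyl)ethenyl]-6,7-dimethoxy-4H-chromen-4-one F1. Hydrogenation over Pd/C (H2 1 atm, EtOAc/MeOH, rt) is stopped once the styryl alkene and the benzyl ether have been consumed. It saturates the bridge, frees the phenol and comes back to the route at 11. Both operations are established for 2-(2-arylethyl)chromones.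

2. Step 3.
   - What may go wrong: Friedel–Crafts self-condensation of the vanillyl cation with the electron-rich ring of a second molecule may compete with capture by sulfinate, and the acid may cause the free sulfinic acid to disproportionate.
   - Fallback: setting out from 4, the C–S bond is made at the sulfide level with a far better nucleophile. Acid-catalysed thioetherification with thiophenol (PhSH, TsOH cat., CH2Cl2, rt) should give 2-methoxy-4-[(phenylsulfanyl)methyl]phenol F2. Oxidation with 30% H2O2 and Na2WO4 (cat.) in MeOH at rt then comes back to the route at 6.

3. Step 1.
   - What may go wrong: self-condensation of ethyl acetate may consume the base, C-acylation of the poorly soluble dianion may be incomplete, and acylation at the phenoxide oxygen may compete.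
   - Fallback: setting out from 1, the acyl transfer is made intramolecular. O-acetylation (Ac2O, pyridine, rt) should give 2-acetyl-4,5-dimethoxyphenyl acetate F3. A Baker–Venkataraman O→C acyl migration (KOtBu, THF, 0 °C → rt; 1 M HCl quench) then comes back to the route at 2.

**Further compounds**
F1 | step 4 | (E)-2-[2-(4-benzyloxy-3-methoxyphenyl)ethenyl]-6,7-dimethoxy-4H-chromen-4-one | COc1cc(/C=C/c2cc(=O)c3cc(OC)c(OC)cc3o2)ccc1OCc1ccccc1
F2 | step 3 | 2-methoxy-4-[(phenylsulfanyl)methyl]phenol | COc1cc(CSc2ccccc2)ccc1O
F3 | step 1 | 2-acetyl-4,5-dimethoxyphenyl acetate | CC(=O)Oc1cc(OC)c(OC)cc1C(C)=O
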